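The runs come from a simulation with made-up constants; noise was put on by code.

I began from a one-step world, D + E → G, where a steady feed simply withholds part of the product [D][E] over time. In that world, while little has reacted, a flask fed D and a flask fed E over the same time lose the same stretch of that product, and that symmetric case was the zero of my scale.

| flask | D | E | remark | time |
|---|---|---|---|---|
| Tuesday's | 1 mM | 1.5 mM | run made earlier |  |
| Thursday's | 1 mM | 0.75 mM | run made earlier |  |
| Wednesday's | 1 mM | 3 mM | run made earlier |  |
| Monday's | 2 mM | 1.5 mM | run made earlier |  |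
| birch | 1.0 mM | 1.50 mM (fed, over 40 s) | all else is in the flask from the start; the feed brings no volume worth counting | 3.0 min |
| alder | 1.0 mM | 1.50 mM (fed, over 2.5 min) | all else is in the flask from the start; the feed brings no volume worth counting | 3.0 min |
| ash | 1.0 mM (fed, over 2.5 min) | 1.50 mM | all else is in the flask from the start; the feed brings no volume worth counting | 3.0 min |
| elm | 1.0 mM | 1.50 mM | everything together at the start | 3.0 min |

Tuesday's run (percent of the D charged)

| time / s | J / % | G / % |
|---|---|---|
| 20.0 | 2 | 0 |
| 40.0 | 0 | 4 |
| 50.0 | 0 | 4 |
| 80.0 | 0 | 13 |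
| 90.0 | 1 | 18 |
| 120 | 11 | 41 |

Thursday's run (percent of the D charged)

| time / min | J / % | G / % |
|---|---|---|
| 0.500 | 0 | 1 |
| 1.00 | 0 | 3 |
| 1.50 | 0 | 4 |
| 2.00 | 2 | 5 |
| 2.50 | 4 | 9 |
| 3.00 | 5 | 13 |

Wednesday's run (percent of the D charged)

| time / min | J / % | G / % |
|---|---|---|
| 0.200 | 2 | 0 |
| 0.667 | 6 | 11 |
| 1.00 | 5 | 55 |
| 1.50 | 24 | 73 |
| 2.50 | 53 | 42 |
| 3.00 | 64 | 37 |

Monday's run (percent of the D charged)

| time / min | J / % | G / % |
|---|---|---|
| 0.250 | 1 | 5 |
| 0.417 | 1 | 0 |
| 0.833 | 2 | 19 |
| 1.50 | 15 | 49 |
| 3.00 | 47 | 29 |

(scatter of a reading: 2 percentage points)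

- the flask that comes out highest in amount of J, in percent of the D charged; "all alike" if 1.5 percentage points covers them all (birch / alder / ash / elm / all alike)
- amount of J at the end, in percent of the D charged, birch
- amount of J at the end, in percent of the D charged, alder
- amount of J at the end, in percent of the D charged, ash
- amount of J at the end, in percent of the D charged, elm

- the numbers in the tables scatter by 2 percentage points (one standard deviation)

While little has reacted, a steady feed over 2.5 min lags the integral of [D][E] by 75.0 s, half the feed time, whichever partner is fed. I therefore defined an equivalent time: the time less that lag, scaled by the product of the charges to Tuesday's charges, which are also elm's.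

birch: 180 s less 20.0 s gives 160 s

alder and ash: 180 s less 75.0 s gives 105 s

elm: 180 s

I tested the scaling first. Thursday's reading at 3.00 min has an equivalent time of 90.0 s, the same as Tuesday's 90.0 s, and G + J stood at 18.0 % and 19.0 %.

For "all alike", these equivalent times would have to fall where J stays within 1.5 percentage points. But Tuesday's J goes from 1 % at 90.0 s to 11 % at 120 s, so this problem stands far from that. At the midpoint, 105 s, I read J as 6.00 % for both alder and ash. Birch and elm lie beyond Tuesday's last reading, so I read no number for them, but elm has the latest equivalent time.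

The forecast began “The runs show an induction period, then take-off”. It gave birch 27 %, alder 7 %, ash 6.5 % and elm 35 %, with elm highest.

The flasks gave birch 28.6 %, elm 37.4 %, and, at equivalent time 105 s, alder 6.85 % and ash 6.82 %; elm came out highest.

    D + E + Z → G + 2 Z (k = 41000 M⁻² s⁻¹)
    D + E → G + Z (k = 0.0610 M⁻¹ s⁻¹)
    G → J (k = 0.00840 s⁻¹)

In ash, the step with Z used E 130 times as fast as the step without Z at 2.68 min, and 260 times as fast at 3.00 min. A flask like ash but with 0.60 mM of E has an equivalent time of 42.0 s, close to Tuesday's 40.0 s, where G read 4 % with a scatter of 2 points, and it ended with G 1.34 % and J 0.409 %.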